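**Retrosynthetic overview**
1. The target is (13R)-8α,15-epoxylabdan-16-yl acetate, with the oxocane O–C15–C14–C13–C12–C11–C9–C8 fused to ring B at C8–C9. End game: acetate ⇐ alcohol 16 ⇐ asymmetric hydrogenation of the Δ12 allylic alcohol 15 (sets C13) ⇐ enoate 14 ⇐ diester 12, whose C15 ester is a temporary activating group.
2. Key disconnection C14–C15: oxocene 12 ⇐ 2,3-sigmatropic shift of oxonium ylide 11 ⇐ 12-alkenyl tetrahydrofuran 9 + ethyl diazoacetate 10. This is a three-carbon ring expansion of a five-membered ether to the eight-membered one.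
3. Enabling feature: the ring oxygen carries C15, and C15–C14–C13(=C12) is an allyl unit whose far end C12 lies only C11–C9 away from C8. Cutting C14–C15 and joining O–C12 contracts the oxocane to the tetrahydrofuran O–C8–C9–C11–C12, the ether ring of sclareolide, and the C16 carbon on C13 (as an ester) makes the allyl unit an acrylate.
4. 9 ⇐ ester 6 (α-methylenation) ⇐ lactol acetate 3 + ketene silyl acetal 4 (C–C bond formation at an oxocarbenium ion) ⇐ (+)-sclareolide 1, which supplies C5, C8, C9 and C10.
5. Ring order: rings A and B and the tetrahydrofuran come with 1; the oxocane is formed last, in step 4, at the expense of the tetrahydrofuran.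

Key step: step 4

**Remarks and assumptions**
- Labdane numbering is used: decalin C1–C10, C17 = methyl on C8, C18/C19 on C4, C20 on C10, side chain C11–C16. The α face is that of H-5 and H-9.
- Assumption for step 2: attack on the α face of C12. The outcome is not critical, because C12 becomes trigonal in step 4.
- Assumption for step 8 and for the chiral catalysts in the fallbacks: the ligand antipode that gives the required C13 configuration is assigned in a pilot run with both enantiomers; the descriptor written for BINAP is provisional.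

**Route**

Step 1
Reactants: 1 (+)-sclareolide
Product: 3 8α,12-epoxy-13,14,15,16-tetranorlabdan-12-yl acetate (lactol acetate; C12 epimers), via aluminium hemiacetal 2 (not isolated)
Conditions: iBu2AlH, CH2Cl2, −78 °C; then pyridine, DMAP, Ac2O, −78 °C → 0 °C
Reagents that add atoms: acetic anhydride CC(=O)OC(C)=O
Why: Reductive acetylation of a lactone: iBu2AlH stops at the tetrahedral aluminium hemiacetal 2 at −78 °C, which is acetylated in place before it can collapse; the acetal centre C12 forms as a mixture, which does not matter because it is ionised in step 2.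

Step 2
Reactants: 3 lactol acetate; 4 1-(tert-butyldimethylsilyloxy)-1-methoxyethene
Product: 6 methyl (12R)-8α,12-epoxy-14,15-dinorlabdan-16-oate, via oxocarbenium triflate 5 (not isolated)
Conditions: TMSOTf (0.2 equiv), CH2Cl2, −78 °C → −40 °C
Reagents that add atoms: none
Why: Mukaiyama-type addition of a ketene silyl acetal to the five-membered oxocarbenium ion 5; the nucleophile should enter C12 from the α face, away from the axial C17 methyl on C8 and the C20 methyl on C10 that cover the β face, which sets C12 as R (side chain cis to H-9).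

Step 3
Reactants: 6 methyl ester
Product: 9 methyl (12R)-8α,12-epoxy-15-norlabd-13(14)-en-16-oate (tetrahydrofuranyl acrylate), via Mannich base 7 (not isolated), via ammonium iodide 8 (not isolated)
Conditions: LiN(iPr)2, THF, −78 °C; Me2N=CH2+ I−, −78 °C → rt; MeI, MeOH, rt; aq. NaHCO3, CH2Cl2, rt
Reagents that add atoms: dimethylmethyleneiminium iodide C=[N+](C)C.[I-]
Why: α-Methylenation of an ester by enolate Mannich reaction, N-quaternisation and E1cB loss of trimethylamine (a far better β-leaving group than the ring alkoxide); the transient C13 centre disappears and C12 is untouched.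

Step 4
Reactants: 9 tetrahydrofuranyl acrylate; 10 ethyl diazoacetate
Product: 12 methyl (12E)-15-(ethoxycarbonyl)-8α,15-epoxylabd-12-en-16-oate (oxocene diester; ring-cis double bond; C15 epimers), via oxonium ylide 11 (not isolated)
Conditions: Cu(hfacac)2 (5 mol %), CH2Cl2, 40 °C, 10 (3 equiv) added by syringe pump over 10 h
Reagents that add atoms: none
Why: The copper carbene formed from 10 is captured by a lone pair of the ring oxygen of 9 to give oxonium ylide 11, which, once its carbanionic carbon (the future C15) lies cis to the 12-alkenyl group after inversion at oxygen, undergoes a concerted 2,3-sigmatropic shift through a five-membered envelope transition state (C15–O–C12–C13=C14) in which C15–C14 forms, O–C12 breaks and the double bond moves to C12=C13. The closest known reaction type is the copper-catalysed intermolecular oxonium-ylide 2,3-shift that expands 2-vinyltetrahydrofurans by three carbons to oxocenes, the oxygen counterpart of the sulfonium-ylide ring-growing reaction. The oxocane is therefore closed by ring enlargement of the five-membered ether rather than by an end-to-end eight-membered cyclisation, so no medium-ring entropy penalty is paid and the trans fusion at C8–C9 is carried over because the C8–O and C9–C11 bonds are not touched. Of the new stereo-elements, C15 forms as an uncontrolled mixture that is erased in step 6, the C12=C13 double bond must be ring-cis (E by the sequence rules) because a trans-cyclooctene is out of reach of the tetrahydrofuran-based transition state, and C12 becomes trigonal so that both C12 epimers of 9 converge. The step needs ylide formation to win over cyclopropanation and over thermal dipolar cycloaddition of 10 to the alkene, and the 2,3-shift to win over a 1,2-shift: the acrylate double bond is too electron-poor for the electrophilic copper carbene yet is a polarity-matched, Michael-type acceptor for the ester-stabilised ylide carbon, slow addition keeps free 10 low, and the allylic C12–O bond is the only one aligned for the 2,3-pathway.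

Step 5
Reactants: 12 oxocene diester
Product: 13 (12E)-8α,15-epoxy-16-methoxy-16-oxolabd-12-ene-15-carboxylic acid (C15 epimers)
Conditions: LiOH·H2O (1.1 equiv), THF–H2O, 0 °C; then 1 M HCl to pH 3
Reagents that add atoms: lithium hydroxide [Li+].[OH-]
Why: Chemoselective saponification: the α-alkoxy ethyl ester at C15 is inductively activated and unhindered, whereas the methyl ester at C16 is conjugated and sits on a fully substituted alkene carbon, so one equivalent of hydroxide at 0 °C should cleave only the former.

Step 6
Reactants: 13 acid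
Product: 14 methyl (12E)-8α,15-epoxylabd-12-en-16-oate
Conditions: 9-mesityl-10-methylacridinium tetrafluoroborate (5 mol %), (PhS)2 (10 mol %), iPr2NEt (20 mol %), CF3CH2OH, 450 nm LEDs, rt
Reagents that add atoms: none
Why: Photoredox hydrodecarboxylation: oxidation of the carboxylate by the excited acridinium, loss of CO2 to the oxygen-stabilised radical at C15 and hydrogen-atom transfer from thiophenol turn C15 into a methylene group and erase its stereocentre; the electron-poor enoate is not oxidised and four-membered ring closure onto it cannot compete with hydrogen transfer.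

Step 7
Reactants: 14 enoate
Product: 15 (12E)-8α,15-epoxylabd-12-en-16-ol
Conditions: iBu2AlH (2.5 equiv), CH2Cl2, −78 °C → 0 °C; aq. potassium sodium tartrate
Reagents that add atoms: none
Why: 1,2-Reduction of a conjugated ester to the allylic alcohol; no stereocentre is formed and the double-bond geometry is kept.

Step 8
Reactants: 15 allylic alcohol
Product: 16 (13R)-8α,15-epoxylabdan-16-ol
Conditions: [Ir(cod)(tBu-PHOX)]B[3,5-(CF3)2C6H3]4 (2 mol %, the appropriate enantiomer for 13R), H2 (50 bar), CH2Cl2, rt
Reagents that add atoms: none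
Why: Iridium-catalysed asymmetric hydrogenation of a trisubstituted allylic alcohol of the type HOCH2–C(R)=CH–R′, a standard substrate class for cationic N,P-ligated iridium catalysts; the chiral catalyst rather than the remote ring stereocentres selects the face of C13, so 13R is set under reagent control by cis addition of H2.

Step 9
Reactants: 16 alcohol
Product: 17 (13R)-8α,15-epoxylabdan-16-yl acetate
Conditions: Ac2O, pyridine, DMAP (cat.), CH2Cl2, 0 °C → rt
Reagents that add atoms: acetic anhydride CC(=O)OC(C)=O
Why: Acetylation of a primary alcohol with nucleophilic catalysis by DMAP; no stereocentre is affected.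

**Compound list**
1 | (+)-sclareolide, (3aR,5aS,9aS,9bR)-3a,6,6,9a-tetramethyldecahydronaphtho[2,1-b]furan-2(1H)-one | O=C1O[C@]2(C)CC[C@H]3C(C)(C)CCC[C@]3(C)[C@H]2C1 | starting material
2 | diisobutylaluminium hemiacetal of 1 (C12 epimers) | CC(C)C[Al](CC(C)C)OC1O[C@]2(C)CC[C@H]3C(C)(C)CCC[C@]3(C)[C@H]2C1 | intermediate
3 | 8α,12-epoxy-13,14,15,16-tetranorlabdan-12-yl acetate (C12 epimers) | CC(=O)OC1O[C@]2(C)CC[C@H]3C(C)(C)CCC[C@]3(C)[C@H]2C1 | intermediate
4 | 1-(tert-butyldimethylsilyloxy)-1-methoxyethene | C=C(OC)O[Si](C)(C)C(C)(C)C | starting material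
5 | O=C12 oxocarbenium triflate of the 8,12-epoxytetranorlabdane | C1=[O+][C@]2(C)CC[C@H]3C(C)(C)CCC[C@]3(C)[C@H]2C1.[O-]S(=O)(=O)C(F)(F)F | intermediate
6 | methyl (12R)-8α,12-epoxy-14,15-dinorlabdan-16-oate | COC(=O)C[C@@H]1O[C@]2(C)CC[C@H]3C(C)(C)CCC[C@]3(C)[C@H]2C1 | intermediate
7 | methyl (12R)-14-(dimethylamino)-8α,12-epoxy-15-norlabdan-16-oate (C13 epimers) | COC(=O)C(CN(C)C)[C@@H]1O[C@]2(C)CC[C@H]3C(C)(C)CCC[C@]3(C)[C@H]2C1 | intermediate
8 | N-methyl ammonium iodide of 7 | COC(=O)C(C[N+](C)(C)C)[C@@H]1O[C@]2(C)CC[C@H]3C(C)(C)CCC[C@]3(C)[C@H]2C1.[I-] | intermediate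
9 | methyl (12R)-8α,12-epoxy-15-norlabd-13(14)-en-16-oate | COC(=O)C(=C)[C@@H]1O[C@]2(C)CC[C@H]3C(C)(C)CCC[C@]3(C)[C@H]2C1 | intermediate
10 | ethyl diazoacetate | CCOC(=O)C=[N+]=[N-] | starting material
11 | oxonium ylide from 9 and the carbene of 10 (configuration at oxygen and C15 open) | COC(=O)C(=C)[C@@H]1[O+]([CH-]C(=O)OCC)[C@]2(C)CC[C@H]3C(C)(C)CCC[C@]3(C)[C@H]2C1 | intermediate
12 | methyl (12E)-15-(ethoxycarbonyl)-8α,15-epoxylabd-12-en-16-oate (C15 epimers) | COC(=O)/C1=C/C[C@H]2[C@@](C)(CC[C@H]3C(C)(C)CCC[C@]23C)OC(C(=O)OCC)C1 | intermediate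
13 | (12E)-8α,15-epoxy-16-methoxy-16-oxolabd-12-ene-15-carboxylic acid (C15 epimers) | COC(=O)/C1=C/C[C@H]2[C@@](C)(CC[C@H]3C(C)(C)CCC[C@]23C)OC(C(O)=O)C1 | intermediate
14 | methyl (12E)-8α,15-epoxylabd-12-en-16-oate | COC(=O)/C1=C/C[C@H]2[C@@](C)(CC[C@H]3C(C)(C)CCC[C@]23C)OCC1 | intermediate
15 | (12E)-8α,15-epoxylabd-12-en-16-ol | OC/C1=C/C[C@H]2[C@@](C)(CC[C@H]3C(C)(C)CCC[C@]23C)OCC1 | intermediate
16 | (13R)-8α,15-epoxylabdan-16-ol | OC[C@H]1CCO[C@]2(C)CC[C@H]3C(C)(C)CCC[C@]3(C)[C@H]2CC1 | intermediate
17 | (13R)-8α,15-epoxylabdan-16-yl acetate | CC(=O)OC[C@H]1CCO[C@]2(C)CC[C@H]3C(C)(C)CCC[C@]3(C)[C@H]2CC1 | target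

**Step count and risks**
Total step count: 9. Longest linear sequence: 9 steps, from 1 to 17.

Steps most likely to fail:

1. Step 4. Carbene transfer to the hindered ring oxygen may be outrun by carbene dimerisation or by cycloaddition of the diazo ester to the acrylate, or the ylide may collapse by a 1,2-shift or a β-elimination instead of the 2,3-shift. The fallback forms the same C14–C15 bond by ring-closing metathesis; it sets out from 1 and comes back at 16.
   - Reduction of 1 with LiAlH4 gives the 8α,12-diol F1.
   - The primary hydroxyl is silylated (tBuMe2SiCl, imidazole) to the silyl ether F2.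
   - The tertiary hydroxyl is vinylated by transfer vinylation ([Ir(cod)Cl]2, Na2CO3, vinyl acetate, toluene, 100 °C) to the vinyl ether F3.
   - Bu4NF frees the primary alcohol F4, which an Appel reaction (CBr4, PPh3, 2,6-lutidine) converts into the bromide F5.
   - The Grignard reagent of F5 (Mg, THF) undergoes copper-catalysed asymmetric SN2′ allylic alkylation (CuBr·SMe2, TaniaPhos, CH2Cl2, −78 °C) with (E)-4-benzyloxy-1-bromobut-2-ene to give the branched diene F6, which carries the C13 stereocentre.
   - Ring-closing metathesis (second-generation Grubbs catalyst, toluene, 80 °C) closes the ring through C14=C15 to the cyclic enol ether F7.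
   - H2 over Pd/C saturates the enol ether and removes the benzyl group to give 16.

2. Step 8. Facial discrimination at C13 may be poor if the preference of the catalyst and the conformational bias of the oxocene oppose each other, or the hindered ring alkene may be slow to bind. The fallback changes the directing group and the catalyst class; it sets out from 14 and comes back at 16. Saponification of 14 (LiOH, THF–MeOH–H2O, 50 °C) gives the unsaturated acid F8. Carboxylate-directed asymmetric hydrogenation of F8 (Ru(OAc)2[(S)-BINAP], H2, MeOH) gives the saturated acid F9 with C13 set. LiAlH4 reduces F9 to 16.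

3. Step 3. The ester enolate may expel the ring alkoxide (retro-oxa-Michael ring opening) before it is trapped, with loss of material and of the C12 configuration. The fallback avoids a strong base; it sets out from 3 and comes back at 9. TMSOTf-promoted addition of the ketene silyl acetal of dimethyl malonate (methyl 3-methoxy-3-(trimethylsilyloxy)acrylate) to 3 gives the malonate F10. One ester is hydrolysed (KOH, 1 equiv, MeOH) to the half-ester F11. Heating F11 with paraformaldehyde and Et2NH in ethyl acetate (decarboxylative Mannich methylenation) gives 9.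

**Further compounds**
F1 | step 4 | 13,14,15,16-tetranorlabdane-8α,12-diol | O[C@]1(C)CC[C@H]2C(C)(C)CCC[C@]2(C)[C@H]1CCO
F2 | step 4 | 12-(tert-butyldimethylsilyloxy)-13,14,15,16-tetranorlabdan-8α-ol | O[C@]1(C)CC[C@H]2C(C)(C)CCC[C@]2(C)[C@H]1CCO[Si](C)(C)C(C)(C)C
F3 | step 4 | 12-(tert-butyldimethylsilyloxy)-8α-(vinyloxy)-13,14,15,16-tetranorlabdane | C=CO[C@]1(C)CC[C@H]2C(C)(C)CCC[C@]2(C)[C@H]1CCO[Si](C)(C)C(C)(C)C
F4 | step 4 | 8α-(vinyloxy)-13,14,15,16-tetranorlabdan-12-ol | C=CO[C@]1(C)CC[C@H]2C(C)(C)CCC[C@]2(C)[C@H]1CCO
F5 | step 4 | 12-bromo-8α-(vinyloxy)-13,14,15,16-tetranorlabdane | C=CO[C@]1(C)CC[C@H]2C(C)(C)CCC[C@]2(C)[C@H]1CCBr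
F6 | step 4 | (13R)-16-(benzyloxy)-8α-(vinyloxy)labd-14-ene (8,15-seco diene) | C=CO[C@]1(C)CC[C@H]2C(C)(C)CCC[C@]2(C)[C@H]1CC[C@H](C=C)COCc1ccccc1
F7 | step 4 | (13R,14Z)-16-(benzyloxy)-8α,15-epoxylabd-14-ene | C(OC[C@H]1/C=C\O[C@]2(C)CC[C@H]3C(C)(C)CCC[C@]3(C)[C@H]2CC1)c1ccccc1
F8 | step 8 | (12E)-8α,15-epoxylabd-12-en-16-oic acid | OC(=O)/C1=C/C[C@H]2[C@@](C)(CC[C@H]3C(C)(C)CCC[C@]23C)OCC1
F9 | step 8 | (13R)-8α,15-epoxylabdan-16-oic acid | OC(=O)[C@H]1CCO[C@]2(C)CC[C@H]3C(C)(C)CCC[C@]3(C)[C@H]2CC1
F10 | step 3 | dimethyl 2-[(12R)-8α,12-epoxy-13,14,15,16-tetranorlabdan-12-yl]malonate | COC(=O)C(C(=O)OC)[C@@H]1O[C@]2(C)CC[C@H]3C(C)(C)CCC[C@]3(C)[C@H]2C1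
F11 | step 3 | 2-[(12R)-8α,12-epoxy-13,14,15,16-tetranorlabdan-12-yl]malonic acid monomethyl ester (C13 epimers) | COC(=O)C(C(O)=O)[C@@H]1O[C@]2(C)CC[C@H]3C(C)(C)CCC[C@]3(C)[C@H]2C1
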